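**Strategy**

The route cuts two neighbouring bonds of ring A at once: the C6–O diaryl ether bond and the C1–CO2H bond, which sit beside the C2 methoxy group as three adjacent substituents. A 3-methoxybenzyne spanning C1–C6 is released from an ortho-silylaryl triflate that already carries the (R)-diol as its acetonide. The hindered ring B phenoxide attacks C6, and the carbanion that appears on C1, next to the methoxy oxygen, is captured by CO2. One operation therefore joins both rings and installs the free acid at the most crowded positions. The stereocentre is set earlier by asymmetric methallylboration, and two mild deprotections finish the synthesis.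

Key step: step 11

Remark: ring A is numbered C1 (carboxyl carbon), C2 (OMe), C3 (side chain), C6 (aryloxy); ring B is numbered from its ether carbon C1'.
Remark: the borane reagent is defined by its origin from (−)-α-pinene, taken to be the commercial (+)-Ipc2BOMe. That enantiomer should deliver the (R) aryl carbinol.

**Route**

Step 1
Reactants: 1 4-hydroxy-2-methoxybenzaldehyde
Product: 2 4-formyl-3-methoxyphenyl N-isopropylcarbamate
Conditions: i-PrNCO, Et3N (cat.), CH2Cl2, 23 °C
Reagents that add atoms: isopropyl isocyanate, CC(C)N=C=O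
Why: Amine-catalysed addition of the phenol to the isocyanate (carbamoylation) masks the phenol with the group that later directs the C1 silylation and that can be removed under mild amine conditions.

Step 2
Reactants: 2 4-formyl-3-methoxyphenyl N-isopropylcarbamate; 3 3-chloro-2-methylpropene
Product: 7 4-[(1R)-1-hydroxy-3-methylbut-3-en-1-yl]-3-methoxyphenyl N-isopropylcarbamate, via methallylmagnesium chloride 4 (not isolated), via B-methallyl diisopinocampheylborane 5 (not isolated), via borinate ester 6 (not isolated)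
Conditions: 3, Mg, THF; (+)-Ipc2BOMe [from (−)-α-pinene], Et2O, −78 → 23 °C; 2, −78 °C; MeOH, pH 7 buffer, 30% H2O2, 0 → 23 °C
Reagents that add atoms: none
Why: Brown asymmetric methallylboration through a closed chair transition state, in which the isopinocampheyl groups from (−)-α-pinene should steer the methallyl unit to the Re face of the aryl aldehyde and so set the (R) carbinol centre; the neutral peroxide work-up spares the base-labile N–H carbamate.

Step 3
Reactants: 7 4-[(1R)-1-hydroxy-3-methylbut-3-en-1-yl]-3-methoxyphenyl N-isopropylcarbamate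
Product: 8 4-[(1R)-1,3-dihydroxy-3-methylbutyl]-3-methoxyphenyl N-isopropylcarbamate
Conditions: Co(acac)2 (cat.), PhSiH3, O2 (1 atm), THF, 23 °C; aq. Na2S2O3
Reagents that add atoms: dioxygen, O=O
Why: Mukaiyama hydration (hydrogen-atom transfer from a cobalt hydride to the 1,1-disubstituted alkene, capture of the tertiary radical by O2, reduction of the peroxide by the silane) should give the Markovnikov tertiary alcohol without touching the benzylic stereocentre.

Step 4
Reactants: 8 4-[(1R)-1,3-dihydroxy-3-methylbutyl]-3-methoxyphenyl N-isopropylcarbamate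
Product: 9 3-methoxy-4-[(4R)-2,2,6,6-tetramethyl-1,3-dioxan-4-yl]phenyl N-isopropylcarbamate
Conditions: 2-methoxypropene, PPTS (cat.), CH2Cl2, 0 → 23 °C; Et3N
Reagents that add atoms: 2-methoxypropene, COC(C)=C
Why: Acid-catalysed ketalisation with the enol ether under kinetic conditions should close the 1,3-dioxane on the secondary/tertiary diol, and the configuration is retained because no bond to the stereocentre is broken.

Step 5
Reactants: 9 3-methoxy-4-[(4R)-2,2,6,6-tetramethyl-1,3-dioxan-4-yl]phenyl N-isopropylcarbamate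
Product: 13 3-methoxy-4-[(4R)-2,2,6,6-tetramethyl-1,3-dioxan-4-yl]-2-(trimethylsilyl)phenyl N-isopropylcarbamate, via N-silyl carbamate 10 (not isolated), via aryllithium 11 (not isolated), via C,N-disilyl carbamate 12 (not isolated)
Conditions: TMEDA, TMSOTf, Et2O, 0 → 23 °C; n-BuLi, TMEDA, −78 °C; TMSCl, −78 → 23 °C; aq. NH4Cl
Reagents that add atoms: chlorotrimethylsilane, C[Si](C)(C)Cl
Why: Directed ortho-metalation in which in situ N-silylation blocks the N–H, n-BuLi/TMEDA removes the C1 proton flanked by the carbamate and the C2 methoxy group, and TMSCl quenches at −78 °C before any anionic Fries shift; premixing the substrate with TMEDA should keep the silyl triflate from opening the ketal.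

Step 6
Reactants: 13 3-methoxy-4-[(4R)-2,2,6,6-tetramethyl-1,3-dioxan-4-yl]-2-(trimethylsilyl)phenyl N-isopropylcarbamate
Product: 15 3-methoxy-4-[(4R)-2,2,6,6-tetramethyl-1,3-dioxan-4-yl]-2-(trimethylsilyl)phenyl trifluoromethanesulfonate, via ortho-silyl phenol 14 (not isolated)
Conditions: DBU, Et2NH, MeCN, 40 °C; then PhNTf2, 23 °C
Reagents that add atoms: N-phenylbis(trifluoromethanesulfonimide), FC(F)(F)S(=O)(=O)N(c1ccccc1)S(=O)(=O)C(F)(F)F
Why: E1cB cleavage of the N–H carbamate by DBU releases isopropyl isocyanate (scavenged by Et2NH) and the ortho-silyl phenoxide, which is triflated in the same pot, the established mild entry to ortho-silylaryl triflates.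

Step 7
Reactants: 16 2-hydroxy-3-methoxy-5-methylbenzaldehyde
Product: 17 2,3-dihydroxy-5-methylbenzaldehyde
Conditions: BBr3, CH2Cl2, −78 → 23 °C; H2O
Reagents that add atoms: none
Why: Lewis acid ether cleavage, in which boron coordinates the methoxy oxygen and bromide attacks the methyl group by SN2; the aldehyde is unaffected.

Step 8
Reactants: 17 2,3-dihydroxy-5-methylbenzaldehyde
Product: 19 3-(benzyloxy)-2-hydroxy-5-methylbenzaldehyde, via disodium dianion 18 (not isolated)
Conditions: NaH (2.2 equiv), DMSO, 23 °C; BnBr (1.0 equiv); aq. HCl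
Reagents that add atoms: benzyl bromide, BrCc1ccccc1
Why: Williamson etherification of the dianion, in which the C2 phenoxide is delocalised into the ortho formyl group, so that the more nucleophilic C3 phenoxide should take the single equivalent of benzyl bromide.

Step 9
Reactants: 19 3-(benzyloxy)-2-hydroxy-5-methylbenzaldehyde
Product: 20 2-(benzyloxy)-6-(hydroxymethyl)-4-methylphenol
Conditions: NaBH4, MeOH/THF, 0 °C
Reagents that add atoms: none
Why: Hydride reduction of the aldehyde by NaBH4 gives the benzylic alcohol and removes the carbonyl that would otherwise intercept the aryl anion of the key step.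

Step 10
Reactants: 20 2-(benzyloxy)-6-(hydroxymethyl)-4-methylphenol
Product: 21 2-(benzyloxy)-6-{[(tert-butyldimethylsilyl)oxy]methyl}-4-methylphenol
Conditions: TBSCl (1.05 equiv), imidazole, CH2Cl2, 0 °C
Reagents that add atoms: tert-butyldimethylsilyl chloride, CC(C)(C)[Si](C)(C)Cl
Why: Selective silylation of the primary benzylic alcohol, since the phenol is hydrogen-bonded and flanked by two ortho substituents and should react more slowly with one equivalent of the silyl chloride.

Step 11
Reactants: 15 3-methoxy-4-[(4R)-2,2,6,6-tetramethyl-1,3-dioxan-4-yl]-2-(trimethylsilyl)phenyl trifluoromethanesulfonate; 21 2-(benzyloxy)-6-{[(tert-butyldimethylsilyl)oxy]methyl}-4-methylphenol; 22 carbon dioxide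
Product: 27 6-[2-(benzyloxy)-6-{[(tert-butyldimethylsilyl)oxy]methyl}-4-methylphenoxy]-2-methoxy-3-[(4R)-2,2,6,6-tetramethyl-1,3-dioxan-4-yl]benzoic acid, via potassium phenoxide 23 (not isolated), via aryne 24 (not isolated), via aryl anion 25 (not isolated), via potassium carboxylate 26 (not isolated)
Conditions: 21 (1.5 equiv), KH, THF, 0 °C; 18-crown-6, dried KF, CO2 (1 atm); 15 added slowly, THF, 0 → 23 °C; cold 10% aq. citric acid
Reagents that add atoms: none
Why: Proposed new method: fluoride attacks the trimethylsilyl group of 15 and triflate departs to give aryne 24; phenoxide 23 bonds through oxygen to C6, the aryne terminus farther from the C2 methoxy substituent, which places carbanion 25 on C1 next to that electronegative oxygen, and CO2 captures it as carboxylate 26. The closest known reactions are the three-component unions of arynes, nitrogen nucleophiles and CO2 that give anthranilic acids under KF/18-crown-6, and the O-arylation of phenols by arynes; the pairing of a phenoxide with CO2 has no precedent. No ring is closed and no stereocentre is formed, and the (R) centre of the dioxane is remote and untouched. Two selectivities are needed: attack at C6 over C1, which the methoxy-induced polarisation of the aryne should secure, and carboxylation over protonation of 25, which an aprotic medium should secure (phenoxide preformed with KH, THF in place of acetonitrile, dried fluoride, no O–H or N–H in either partner). Reversible capture of 23 by CO2 as an aryl carbonate should only lower its free concentration, and slow release of 24 against an excess of 23 should keep carboxylate 26 from adding to a second aryne.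

Step 12
Reactants: 27 6-[2-(benzyloxy)-6-{[(tert-butyldimethylsilyl)oxy]methyl}-4-methylphenoxy]-2-methoxy-3-[(4R)-2,2,6,6-tetramethyl-1,3-dioxan-4-yl]benzoic acid
Product: 28 6-[2-{[(tert-butyldimethylsilyl)oxy]methyl}-6-hydroxy-4-methylphenoxy]-2-methoxy-3-[(4R)-2,2,6,6-tetramethyl-1,3-dioxan-4-yl]benzoic acid
Conditions: H2 (1 atm), 10% Pd/C, EtOAc, 23 °C
Reagents that add atoms: none
Why: Heterogeneous hydrogenolysis of the aryl benzyl ether, which in neutral ethyl acetate at 1 atm should be much faster than cleavage of the benzylic C–O bonds held in the dioxane and the silyl ether.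

Step 13
Reactants: 28 6-[2-{[(tert-butyldimethylsilyl)oxy]methyl}-6-hydroxy-4-methylphenoxy]-2-methoxy-3-[(4R)-2,2,6,6-tetramethyl-1,3-dioxan-4-yl]benzoic acid
Product: 29 6-[2-hydroxy-6-(hydroxymethyl)-4-methylphenoxy]-3-[(1R)-1,3-dihydroxy-3-methylbutyl]-2-methoxybenzoic acid (CNP0452050.1)
Conditions: AcOH/THF/H2O (3:1:1), 23 → 35 °C
Reagents that add atoms: none
Why: Mild acid hydrolysis should cleave both the strained ketal and the primary silyl ether without ionising the electron-rich benzylic carbinol, so the (R) centre is kept.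

**Compound list**

1 | 4-hydroxy-2-methoxybenzaldehyde | COc1cc(O)ccc1C=O | starting material
2 | 4-formyl-3-methoxyphenyl N-isopropylcarbamate | COc1cc(OC(=O)NC(C)C)ccc1C=O | intermediate
3 | 3-chloro-2-methylpropene | CC(=C)CCl | starting material
4 | methallylmagnesium chloride (not isolated) | CC(=C)C[Mg]Cl | intermediate
5 | B-(2-methylallyl)diisopinocampheylborane, both isopinocampheyl groups from (−)-α-pinene (not isolated) | CC(=C)CB([C@H]1C[C@H]2C[C@@H]([C@@H]1C)C2(C)C)[C@H]1C[C@H]2C[C@@H]([C@@H]1C)C2(C)C | intermediate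
6 | diisopinocampheylborinate ester of alcohol 7 (not isolated) | COc1c([C@H](OB([C@H]2C[C@H]3C[C@@H]([C@@H]2C)C3(C)C)[C@H]2C[C@H]3C[C@@H]([C@@H]2C)C3(C)C)CC(C)=C)ccc(OC(=O)NC(C)C)c1 | intermediate
7 | 4-[(1R)-1-hydroxy-3-methylbut-3-en-1-yl]-3-methoxyphenyl N-isopropylcarbamate | COc1c([C@H](O)CC(C)=C)ccc(OC(=O)NC(C)C)c1 | intermediate
8 | 4-[(1R)-1,3-dihydroxy-3-methylbutyl]-3-methoxyphenyl N-isopropylcarbamate | COc1c([C@H](O)CC(C)(C)O)ccc(OC(=O)NC(C)C)c1 | intermediate
9 | 3-methoxy-4-[(4R)-2,2,6,6-tetramethyl-1,3-dioxan-4-yl]phenyl N-isopropylcarbamate | COc1c([C@H]2CC(C)(C)OC(C)(C)O2)ccc(OC(=O)NC(C)C)c1 | intermediate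
10 | N-trimethylsilyl derivative of carbamate 9 (not isolated) | COc1c([C@H]2CC(C)(C)OC(C)(C)O2)ccc(OC(=O)N(C(C)C)[Si](C)(C)C)c1 | intermediate
11 | 2-lithio derivative of 10, lithium on ring A C1 (not isolated) | COc1c([C@H]2CC(C)(C)OC(C)(C)O2)ccc(OC(=O)N(C(C)C)[Si](C)(C)C)c1[Li] | intermediate
12 | 2-(trimethylsilyl) derivative of 10 (not isolated) | COc1c([C@H]2CC(C)(C)OC(C)(C)O2)ccc(OC(=O)N(C(C)C)[Si](C)(C)C)c1[Si](C)(C)C | intermediate
13 | 3-methoxy-4-[(4R)-2,2,6,6-tetramethyl-1,3-dioxan-4-yl]-2-(trimethylsilyl)phenyl N-isopropylcarbamate | COc1c([C@H]2CC(C)(C)OC(C)(C)O2)ccc(OC(=O)NC(C)C)c1[Si](C)(C)C | intermediate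
14 | 3-methoxy-4-[(4R)-2,2,6,6-tetramethyl-1,3-dioxan-4-yl]-2-(trimethylsilyl)phenol (not isolated) | COc1c([C@H]2CC(C)(C)OC(C)(C)O2)ccc(O)c1[Si](C)(C)C | intermediate
15 | 3-methoxy-4-[(4R)-2,2,6,6-tetramethyl-1,3-dioxan-4-yl]-2-(trimethylsilyl)phenyl trifluoromethanesulfonate | COc1c([C@H]2CC(C)(C)OC(C)(C)O2)ccc(OS(=O)(=O)C(F)(F)F)c1[Si](C)(C)C | intermediate
16 | 2-hydroxy-3-methoxy-5-methylbenzaldehyde | COc1cc(C)cc(C=O)c1O | starting material
17 | 2,3-dihydroxy-5-methylbenzaldehyde | Oc1cc(C)cc(C=O)c1O | intermediate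
18 | disodium dianion of 17 (not isolated) | [Na+].[Na+].[O-]c1cc(C)cc(C=O)c1[O-] | intermediate
19 | 3-(benzyloxy)-2-hydroxy-5-methylbenzaldehyde | O=Cc1cc(C)cc(OCc2ccccc2)c1O | intermediate
20 | 2-(benzyloxy)-6-(hydroxymethyl)-4-methylphenol | OCc1cc(C)cc(OCc2ccccc2)c1O | intermediate
21 | 2-(benzyloxy)-6-{[(tert-butyldimethylsilyl)oxy]methyl}-4-methylphenol | Oc1c(OCc2ccccc2)cc(C)cc1CO[Si](C)(C)C(C)(C)C | intermediate
22 | carbon dioxide | O=C=O | starting material
23 | potassium phenoxide of 21 (not isolated) | [K+].[O-]c1c(OCc2ccccc2)cc(C)cc1CO[Si](C)(C)C(C)(C)C | intermediate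
24 | 3-methoxy-4-[(4R)-2,2,6,6-tetramethyl-1,3-dioxan-4-yl]benzyne, triple bond between ring A C1 and C6 (not isolated) | COC1=C([C@H]2CC(C)(C)OC(C)(C)O2)C=CC#C1 | intermediate
25 | potassium aryl anion at ring A C1 after phenoxide addition (not isolated) | COc1c([C@H]2CC(C)(C)OC(C)(C)O2)ccc(Oc2c(OCc3ccccc3)cc(C)cc2CO[Si](C)(C)C(C)(C)C)[c-]1.[K+] | intermediate
26 | potassium salt of acid 27 (not isolated) | COc1c([C@H]2CC(C)(C)OC(C)(C)O2)ccc(Oc2c(OCc3ccccc3)cc(C)cc2CO[Si](C)(C)C(C)(C)C)c1C(=O)[O-].[K+] | intermediate
27 | 6-[2-(benzyloxy)-6-{[(tert-butyldimethylsilyl)oxy]methyl}-4-methylphenoxy]-2-methoxy-3-[(4R)-2,2,6,6-tetramethyl-1,3-dioxan-4-yl]benzoic acid | COc1c([C@H]2CC(C)(C)OC(C)(C)O2)ccc(Oc2c(OCc3ccccc3)cc(C)cc2CO[Si](C)(C)C(C)(C)C)c1C(=O)O | intermediate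
28 | 6-[2-{[(tert-butyldimethylsilyl)oxy]methyl}-6-hydroxy-4-methylphenoxy]-2-methoxy-3-[(4R)-2,2,6,6-tetramethyl-1,3-dioxan-4-yl]benzoic acid | COc1c([C@H]2CC(C)(C)OC(C)(C)O2)ccc(Oc2c(O)cc(C)cc2CO[Si](C)(C)C(C)(C)C)c1C(=O)O | intermediate
29 | 6-[2-hydroxy-6-(hydroxymethyl)-4-methylphenoxy]-3-[(1R)-1,3-dihydroxy-3-methylbutyl]-2-methoxybenzoic acid | COc1c([C@H](O)CC(C)(C)O)ccc(Oc2c(O)cc(C)cc2CO)c1C(=O)O | target

**Step count and risks**

Total: 13 steps. Longest linear sequence: 9 steps (steps 1–6, 11, 12, 13); the ring B branch is 4 steps (7–10).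

Steps most likely to fail:

Step 11 (the one step beyond known chemistry). Protonation of the C1 carbanion by adventitious proton sources may outrun carboxylation, or CO2 may tie up the phenoxide as its carbonate so that the aryne is consumed by other nucleophiles. The fallback uses known chemistry, sets out from 15 and 21, and returns at 27. The aryne is generated with CsF in MeCN at 23 °C in the presence of neutral phenol 21. This is the established O-arylation of phenols, in which the C1 anion is simply protonated, and it should give the diaryl ether (4R)-4-{4-[2-(benzyloxy)-6-{[(tert-butyldimethylsilyl)oxy]methyl}-4-methylphenoxy]-2-methoxyphenyl}-2,2,6,6-tetramethyl-1,3-dioxane F1. Directed ortho-lithiation of F1 (n-BuLi, TMEDA, THF, −78 → −20 °C) at C1, the only ring position flanked by two ether oxygens, should give the C1 aryllithium F2. F2 is carboxylated with CO2 and acidified with cold citric acid to 27. The same two bonds are then made in two operations with the same regiochemical logic.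

Step 5. The silyl triflate used for N-silylation may open the strained ketal, or metalation may stray to C5 or be followed by carbamoyl migration. The fallback sets out from 9 and returns at 14; it replaces the N–H carbamate by one that needs no silyl triflate. DBU/Et2NH in MeCN at 40 °C releases 3-methoxy-4-[(4R)-2,2,6,6-tetramethyl-1,3-dioxan-4-yl]phenol F3. NaH and diethylcarbamoyl chloride in THF give the corresponding N,N-diethylcarbamate F4. s-BuLi/TMEDA in THF at −78 °C lithiates C1 to give the aryllithium F5, and TMSCl converts it into the 2-(trimethylsilyl) N,N-diethylcarbamate F6. LiAlH4 in THF then removes the carbamoyl group reductively to give phenol 14, which is isolated and triflated with PhNTf2 as in the second stage of step 6.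

Step 8. Alkylation may occur at the wrong phenolic oxygen or at both. The fallback sets out from 17 and returns at 19. Exhaustive benzylation (BnBr, K2CO3, DMF, 23 °C) gives 2,3-bis(benzyloxy)-5-methylbenzaldehyde F7. MgBr2·OEt2 in toluene/Et2O at reflux then removes only the benzyl group ortho to the formyl group, through chelation between the carbonyl and the C2 ether oxygen, to give 19.

**Further compounds**

F1 | step 11 | (4R)-4-{4-[2-(benzyloxy)-6-{[(tert-butyldimethylsilyl)oxy]methyl}-4-methylphenoxy]-2-methoxyphenyl}-2,2,6,6-tetramethyl-1,3-dioxane | COc1c([C@H]2CC(C)(C)OC(C)(C)O2)ccc(Oc2c(OCc3ccccc3)cc(C)cc2CO[Si](C)(C)C(C)(C)C)c1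
F2 | step 11 | C1 aryllithium of F1 (lithium between the methoxy and aryloxy groups) | COc1c([C@H]2CC(C)(C)OC(C)(C)O2)ccc(Oc2c(OCc3ccccc3)cc(C)cc2CO[Si](C)(C)C(C)(C)C)c1[Li]
F3 | step 5 | 3-methoxy-4-[(4R)-2,2,6,6-tetramethyl-1,3-dioxan-4-yl]phenol | COc1c([C@H]2CC(C)(C)OC(C)(C)O2)ccc(O)c1
F4 | step 5 | 3-methoxy-4-[(4R)-2,2,6,6-tetramethyl-1,3-dioxan-4-yl]phenyl N,N-diethylcarbamate | COc1c([C@H]2CC(C)(C)OC(C)(C)O2)ccc(OC(=O)N(CC)CC)c1
F5 | step 5 | 2-lithio derivative of F4 (lithium on ring A C1) | COc1c([C@H]2CC(C)(C)OC(C)(C)O2)ccc(OC(=O)N(CC)CC)c1[Li]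
F6 | step 5 | 3-methoxy-4-[(4R)-2,2,6,6-tetramethyl-1,3-dioxan-4-yl]-2-(trimethylsilyl)phenyl N,N-diethylcarbamate | COc1c([C@H]2CC(C)(C)OC(C)(C)O2)ccc(OC(=O)N(CC)CC)c1[Si](C)(C)C
F7 | step 8 | 2,3-bis(benzyloxy)-5-methylbenzaldehyde | O=Cc1cc(C)cc(OCc2ccccc2)c1OCc1ccccc1
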